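The numbers of this flask are invented, and the outcome is calculated.

Reckon how much target each of these flasks holds at the end, adding one process at a time.

all flasks: substrate 20 mM; capture agent 0.400 mM; time 15 h

|  | first nucleophile | second nucleophile | remark |
|---|---|---|---|
| theta | 1.50 equiv | 0.600 equiv | everything together at the start |
| beta | 1.50 equiv (fed, over 20 min) | 0.600 equiv | all else is in the flask from the start; the feed brings no volume worth counting |
| epsilon | 1.50 equiv (fed, over 3.0 h) | 0.600 equiv | all else is in the flask from the start; the feed brings no volume worth counting |
| delta | 1.50 equiv | 0.600 equiv (fed, over 3.0 h) | all else is in the flask from the start; the feed brings no volume worth counting |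

    substrate ⇌ open intermediate (K1 = 0.0230, k1 = 0.00108 min⁻¹)
    first nucleophile + open intermediate → target (k2 = 3.00 L mol⁻¹ min⁻¹)
    second nucleophile + open intermediate → other capture product (k3 = 0.348 L mol⁻¹ min⁻¹)
    open intermediate + capture agent → trapped intermediate (k4 = 1.14 L mol⁻¹ min⁻¹)
    crystals ⇌ target, rate k5*(cs5 - [target]) while solid is left; crystals form when [target] > cs5 (cs5 = 3.2 mM, k5 = 0.588 min⁻¹)
    target ⇌ isomer of the product (K6 = 6.13, k6 = 0.00223 min⁻¹)

1. the flask that comes out highest in amount of target, in percent of the substrate charged, or "all alike" when all lie within 1.5 percentage points (theta / beta / epsilon / delta / all alike)
2. target at the end, in percent of the substrate charged, theta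
3. target at the end, in percent of the substrate charged, beta
4. target at the end, in percent of the substrate charged, epsilon
5. target at the end, in percent of the substrate charged, delta

- target is meant together with its crystals
- solid, in amounts per volume of the solution: crystals
- run time (theta): 15 h

I start with the opening of the substrate and nothing going back, which in theta leaves 37.8% of the substrate. Then I add the way back. An open intermediate closes at 0.0470 min⁻¹, or the first nucleophile catches it at a pseudo-first-order constant proportional to c(first nucleophile). This gives my zero: the even-odds concentration c* = 15.7 mM, the c(first nucleophile) at which capture and closing tie and half of the openings go forward. Any other flask has the forward share c/(c + c*). Theta starts at 30.0 mM, above c*, so its share is 65.7%. Holding that share would use enough first nucleophile to leave 20.6 mM, where the share is 56.8%. The mean of the two, 61.2%, leaves 55.1% of the substrate, so 8.97 mM is caught.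

Now the rest. The second nucleophile and the capture agent together take 5.15% of what the first nucleophile takes at the start, a small part. Target therefore forms at 0.808 mM h⁻¹ and reaches 3.2 mM in about 3.96 h. While crystals last, dissolved target stands at that level and isomerisation drains it at a steady forward rate, which takes 4.73 mM by the end. That leaves theta with 18.9%.

In epsilon the first nucleophile climbs over 3.0 h and, without uptake, averages 15.0 mM, close to c*, so I take the share at that level, near half, for the feed. That forfeits 0.611 mM, but later saturation repays 53.0% of it. Epsilon should end 1.4 percentage points under theta, less than the margin. Beta's feed is shorter, and delta merely delays a minor side path, so I expect the flasks to stay inside the margin.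

The forecast also says all alike, but it puts theta higher than my figure, at 20.5%, with 20.4% for beta, 20.1% for epsilon and 20.7% for delta, holding that “all four flasks land within about a point”. The simulation gives all alike: 20.1% for theta, 20.1% for beta, 19.7% for epsilon and 20.2% for delta.

Theta ends with 21.4 mM of first nucleophile, still above c*, and with 54.2% of its substrate. The neighbour is epsilon with 0.900 equiv of first nucleophile, still fed over 3.0 h, so 18.0 mM is the sum fed, and without uptake c(first nucleophile) averages 9.00 mM during the feed, below c*, for a share of 36.5%. By my reckoning the end of the feed leaves 93.1% of the substrate and 16.6 mM of first nucleophile, where the share is 51.5%. Holding that share to the end would leave 10.5 mM, and the mean of the two shares leaves 65.2% of the substrate. That flask reads 62.8% of substrate and ends with 11.5 mM of first nucleophile, below c*. It holds 0% crystals, 17.8% isomer of the product and 14.7% target.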